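**Plan**

- Cuts: C11=C12 and C11'=C12' (two Wittig reactions on the C10 trienedial), then C7=C8 and C9–C10 of each C15 phosphonium salt back to a ring aldehyde, then C1–C6 and C4=C5 in each ring (carotenoid numbering; ring A is the prenyl end, 2,6-cis; ring B the hydroxylated end, 2,6-trans).
- Enabling feature: the quaternary C1 (gem-dimethyl) lies next to the C6 methine and, through C2–C3, faces the C4=C5 alkene whose methyl sits on C5; C1 can therefore be a tertiary radical, C6 the acceptor carbon of a vinylphosphonium salt, C5 the resulting ylide carbon and C4 an aldehyde.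
- Forward: (R)-carvone is cut down to a C9 aldehyde ester (isopropenyl = C1 with both methyls, CH2CHO = C3–C4, CH2CO2Et = first two side-chain carbons); one radical addition/Wittig annulation with a butynoate-derived vinylphosphonium salt builds the cyclohexene of both end groups.
- The trans diester goes on to ring B and part of it is epimerised at C6 to the cis diester for ring A; each is elaborated (side chain by Wittig; C15 chain by HWE, vinyl Grignard, PPh3·HBr), the ring A salt and then the ring B salt are joined to the C10 dialdehyde, and the side-chain ester is reduced last.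
- Stereochemistry: C2 and C2' both come from C5 of (R)-carvone; the trans C6' of ring B is taken from the annulation by separation, the cis C6 of ring A is set by kinetic protonation of the ring ester dienolate; alkene geometry comes from stabilised ylides and thermal equilibration.

Key step: step 5

Remark: the double-bond geometry of the vinylphosphonium salt made in step 4 is taken to be irrelevant, since it is lost in the radical addition; the salt is drawn as the E isomer.

**Route**

Step 1
Reactants: 1 (R)-(−)-carvone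
Product: 2 (1R,4R,6R)-1-methyl-4-(prop-1-en-2-yl)-7-oxabicyclo[4.1.0]heptan-2-one (carvone 2,3-epoxide, oxirane trans to isopropenyl)
Conditions: 30% aq. H2O2, NaOH (cat.), MeOH, 0 °C
Reagents that add atoms: hydrogen peroxide OO
Why: Weitz–Scheffer nucleophilic epoxidation attacks only the enone double bond, anti to the isopropenyl group, and both new centres are destroyed in step 2 while the carvone stereocentre is untouched.

Step 2
Reactants: 2 carvone epoxide
Product: 4 (3R)-5-oxo-3-(prop-1-en-2-yl)pentanoic acid, via keto diol 3 (not isolated)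
Conditions: H5IO6 (2.5 equiv), THF/H2O, 0 °C to rt
Reagents that add atoms: periodic acid OI(O)(O)(O)(O)=O; water O
Why: Periodic acid hydrolyses the epoxide and then cleaves both the glycol bond and the α-dicarbonyl bond around the former C2 (Malaprade-type cleavage), which removes C2 and its methyl as acetic acid and leaves the ketone carbon as CO2H and the former C3 as CHO, with the stereocentre unchanged between two arms that differ only in oxidation level.

Step 3
Reactants: 4 aldehyde acid
Product: 5 ethyl (3R)-5-oxo-3-(prop-1-en-2-yl)pentanoate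
Conditions: EtI, KHCO3, DMF, rt
Reagents that add atoms: iodoethane CCI
Why: O-alkylation of the carboxylate under nearly neutral conditions esterifies the acid without acetalising or enolising the aldehyde, and the ethyl ester allows ethoxide to be used later without ester scrambling.

Step 4
Reactants: 6 ethyl but-2-ynoate
Product: 7 [(2E)-4-ethoxy-4-oxobut-2-en-2-yl]triphenylphosphonium bromide
Conditions: PPh3·HBr, CH2Cl2, rt
Reagents that add atoms: triphenylphosphine hydrobromide c1ccccc1[PH+](c1ccccc1)c1ccccc1.[Br-]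
Why: Conjugate hydrophosphination of the ynoate (phosphine adds to the β-carbon, then protonation) is the known way to β-phosphonioacrylate vinylphosphonium salts.

Step 5
Reactants: 5 ethyl (3R)-5-oxo-3-(prop-1-en-2-yl)pentanoate; 7 vinylphosphonium bromide
Product: 10 ethyl (1S,5R)-5-(2-ethoxy-2-oxoethyl)-2,6,6-trimethylcyclohex-2-ene-1-carboxylate (2,6-trans), via alkylphosphonium bromide 8 (not isolated), via ylide 9 (not isolated)
Conditions: Fe(acac)3 (0.3 equiv), PhSiH3 (2.5 equiv), 7 (2 equiv), EtOH/THF, 60 °C; then NaOEt, EtOH, 0 °C to rt; chromatography, trans epimer collected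
Reagents that add atoms: none
Why: Proposed new method: the iron hydride formed from Fe(acac)3 and PhSiH3 transfers a hydrogen atom to the CH2 terminus of the isopropenyl group of 5 (Markovnikov metal-hydride hydrogen-atom transfer), the tertiary radical at C1 adds to the unsubstituted alkene carbon of 7 (β to phosphorus, α to the ester) to form C1–C6, and reduction and protonation of the α-phosphonio radical give salt 8; ethoxide then forms ylide 9, whose carbon (C5) attacks the aldehyde carbon (C4), and the oxaphosphetane collapses to the C4=C5 alkene and Ph3PO. The closest known reactions are the iron-mediated reductive coupling of 1,1-disubstituted alkenes with electron-poor alkenes (Giese type), radical addition to vinylphosphonium salts followed by Wittig olefination, and the intramolecular Wittig reaction. The six-membered ring is closed in the Wittig stage by 6-exo-trig attack of the ylide carbon on the formyl group. C2 comes unchanged from carvone (it is not α to a carbonyl group), whereas C6 is created without useful 1,3-induction across the quaternary carbon, so both C6 epimers should form; the trans epimer 10 needed for ring B is isolated by chromatography, and the cis epimer that accompanies it is the same compound that step 6 makes from surplus 10 and is combined with that material. The step needs hydrogen-atom transfer to the electron-rich isopropenyl group and not to the acceptor (polarity match, excess of 7), attack at the CH terminus of 7 (directed by the phosphonium group and by sterics), and ylide formation with ring closure faster than loss of PPh3 by β-elimination (six-membered intramolecular Wittig, hindered C6–H).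

Step 6
Reactants: 10 trans diester (the part not needed for ring B)
Product: 12 ethyl (1R,5R)-5-(2-ethoxy-2-oxoethyl)-2,6,6-trimethylcyclohex-2-ene-1-carboxylate (2,6-cis), via dilithium bis-enolate 11 (not isolated)
Conditions: LiN(i-Pr)2 (2.4 equiv), THF, −78 °C; then t-BuCO2H (4 equiv) in THF, −78 °C; chromatography, recovered 10 resubmitted
Reagents that add atoms: none
Why: Double deprotonation gives the side-chain enolate and the ring ester dienolate, whose kinetic protonation takes place at the α-carbon (deconjugative protonation of cyclogeranate-type dienolates) from the face opposite the pseudoaxial C1 methyl group in the conformer with the C2 side chain equatorial, so the new hydrogen should end up trans to the side chain and the 2,6-cis ester should result, while C2 is not acidic and is untouched.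

Step 7
Reactants: 10 trans diester
Product: 13 [(1S,5R)-5-(2-hydroxyethyl)-2,6,6-trimethylcyclohex-2-en-1-yl]methanol
Conditions: LiAlH4, THF, 0 °C to rt
Reagents that add atoms: none
Why: LiAlH4 reduction converts both esters into primary alcohols without touching either stereocentre or the ring alkene.

Step 8
Reactants: 13 trans diol
Product: 14 (1S,5R)-2,6,6-trimethyl-5-(2-oxoethyl)cyclohex-2-ene-1-carbaldehyde
Conditions: Dess–Martin periodinane (2.4 equiv), NaHCO3, CH2Cl2, 0 °C to rt
Reagents that add atoms: none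
Why: Dess–Martin oxidation of both alcohols under buffered, non-basic conditions gives the dialdehyde without epimerising the formyl-bearing ring carbon or moving the ring double bond into conjugation, and the trans arrangement rules out an intramolecular aldol reaction.

Step 9
Reactants: 14 trans dialdehyde
Product: 15 ethyl (2E)-4-[(1R,5S)-5-formyl-4,6,6-trimethylcyclohex-3-en-1-yl]-2-methylbut-2-enoate
Conditions: Ph3P=C(CH3)CO2Et (1.05 equiv), CH2Cl2, 0 °C to rt
Reagents that add atoms: ethyl 2-(triphenyl-λ5-phosphanylidene)propanoate CCOC(=O)C(C)=P(c1ccccc1)(c1ccccc1)c1ccccc1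
Why: Wittig olefination with a stabilised ylide is E-selective and at room temperature reacts only with the unhindered CH2CHO group, because the ring aldehyde sits on a carbon flanked by the quaternary centre.

Step 10
Reactants: 15 enoate aldehyde
Product: 16 ethyl (2E)-2-methyl-4-[(1R,5S)-4,6,6-trimethyl-5-[(1E)-3-oxobut-1-en-1-yl]cyclohex-3-en-1-yl]but-2-enoate
Conditions: (EtO)2P(O)CH2C(O)CH3, Ba(OH)2, THF/H2O (40:1), rt
Reagents that add atoms: diethyl (2-oxopropyl)phosphonate CCOP(=O)(CC(C)=O)OCC
Why: Horner–Wadsworth–Emmons olefination under Ba(OH)2 conditions, which are mild enough for α-branched enolisable aldehydes, gives the E-enone of the α-ionone type.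

Step 11
Reactants: 16 enone
Product: 17 ethyl (2E)-4-[(1R,5S)-5-[(1E)-3-hydroxy-3-methylpenta-1,4-dien-1-yl]-4,6,6-trimethylcyclohex-3-en-1-yl]-2-methylbut-2-enoate (both carbinol epimers)
Conditions: CH2=CHMgBr (1.1 equiv), THF, −78 °C
Reagents that add atoms: vinylmagnesium bromide C=C[Mg]Br
Why: 1,2-Addition of the vinyl Grignard reagent goes to the methyl ketone, which is far more electrophilic than the α-methyl enoate at −78 °C, and the uncontrolled carbinol centre is lost in step 12.

Step 12
Reactants: 17 vinyl carbinol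
Product: 18 [(2E,4E)-5-[(1S,5R)-5-[(2E)-4-ethoxy-3-methyl-4-oxobut-2-en-1-yl]-2,6,6-trimethylcyclohex-2-en-1-yl]-3-methylpenta-2,4-dien-1-yl]triphenylphosphonium bromide
Conditions: PPh3·HBr, CH2Cl2/EtOH, rt
Reagents that add atoms: triphenylphosphine hydrobromide c1ccccc1[PH+](c1ccccc1)c1ccccc1.[Br-]
Why: Ionisation of the tertiary doubly allylic alcohol and capture of the pentadienyl cation at its primary terminus by PPh3 (the standard vinyl carbinol route to C15 Wittig salts) gives the conjugated E,E-dienyl salt and leaves the enoate alone.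

Step 13
Reactants: 12 cis diester
Product: 19 ethyl (1R,5R)-2,6,6-trimethyl-5-(2-oxoethyl)cyclohex-2-ene-1-carboxylate
Conditions: i-Bu2AlH (1.05 equiv), CH2Cl2, −78 °C
Reagents that add atoms: none
Why: Partial ester reduction with i-Bu2AlH at −78 °C stops at the aldehyde and is chemoselective for the unhindered acetate arm over the ester on the carbon flanked by the quaternary centre.

Step 14
Reactants: 19 cis aldehyde ester
Product: 20 ethyl (1R,5S)-2,6,6-trimethyl-5-(3-methylbut-2-en-1-yl)cyclohex-2-ene-1-carboxylate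
Conditions: i-PrPPh3I, n-BuLi, THF, −78 to 0 °C; then 19, −78 °C to rt
Reagents that add atoms: isopropyltriphenylphosphonium iodide CC(C)[P+](c1ccccc1)(c1ccccc1)c1ccccc1.[I-]
Why: Wittig olefination with isopropylidenetriphenylphosphorane turns CH2CHO into the prenyl group, and the hindered ester α-hydrogen is not removed by the ylide at low temperature, so the cis configuration is kept.

Step 15
Reactants: 20 cis prenyl ester
Product: 21 [(1R,5S)-2,6,6-trimethyl-5-(3-methylbut-2-en-1-yl)cyclohex-2-en-1-yl]methanol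
Conditions: LiAlH4, Et2O, 0 °C
Reagents that add atoms: none
Why: LiAlH4 reduction of the hindered ester gives the primary alcohol with no change at the stereocentres.

Step 16
Reactants: 21 cis alcohol
Product: 22 (1R,5S)-2,6,6-trimethyl-5-(3-methylbut-2-en-1-yl)cyclohex-2-ene-1-carbaldehyde
Conditions: Dess–Martin periodinane, NaHCO3, CH2Cl2, 0 °C
Reagents that add atoms: none
Why: Dess–Martin oxidation works without base, so the epimerisable formyl-bearing centre of the cis aldehyde is kept.

Step 17
Reactants: 22 cis aldehyde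
Product: 23 (3E)-4-[(1R,5S)-2,6,6-trimethyl-5-(3-methylbut-2-en-1-yl)cyclohex-2-en-1-yl]but-3-en-2-one
Conditions: (EtO)2P(O)CH2C(O)CH3, Ba(OH)2, THF/H2O (40:1), rt
Reagents that add atoms: diethyl (2-oxopropyl)phosphonate CCOP(=O)(CC(C)=O)OCC
Why: Horner–Wadsworth–Emmons olefination under the weakly basic Ba(OH)2 conditions gives the E-enone, after which the ring methine is only vinylogously activated and configurationally more robust.

Step 18
Reactants: 23 enone
Product: 24 (1E)-3-methyl-1-[(1R,5S)-2,6,6-trimethyl-5-(3-methylbut-2-en-1-yl)cyclohex-2-en-1-yl]penta-1,4-dien-3-ol (both carbinol epimers)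
Conditions: CH2=CHMgBr, THF, −78 °C
Reagents that add atoms: vinylmagnesium bromide C=C[Mg]Br
Why: 1,2-Addition of the vinyl Grignard reagent to the enone carbonyl gives the vinyl carbinol, whose new centre is lost in step 19.

Step 19
Reactants: 24 vinyl carbinol
Product: 25 [(2E,4E)-3-methyl-5-[(1R,5S)-2,6,6-trimethyl-5-(3-methylbut-2-en-1-yl)cyclohex-2-en-1-yl]penta-2,4-dien-1-yl]triphenylphosphonium bromide
Conditions: PPh3·HBr, MeOH, rt
Reagents that add atoms: triphenylphosphine hydrobromide c1ccccc1[PH+](c1ccccc1)c1ccccc1.[Br-]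
Why: Acid ionisation of the tertiary allylic alcohol and capture of the dienyl cation at the primary terminus by PPh3 gives the C15 Wittig salt, and isolated trisubstituted alkenes such as the prenyl group are known to survive these conditions.

Step 20
Reactants: 25 ring A phosphonium salt; 26 (2E,4E,6E)-2,7-dimethylocta-2,4,6-trienedial
Product: 28 (2E,4E,6E,8E,10E,12E)-2,7,11-trimethyl-13-[(1R,5S)-2,6,6-trimethyl-5-(3-methylbut-2-en-1-yl)cyclohex-2-en-1-yl]trideca-2,4,6,8,10,12-hexaenal, via ylide 27 (not isolated)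
Conditions: 26 (3 equiv), NaOMe, MeOH/CH2Cl2, 0 °C to rt, dark; then heptane, 80 °C (Z to E equilibration)
Reagents that add atoms: none
Why: Wittig olefination of the semistabilised ylide with one formyl group of the dialdehyde used in excess (statistical mono-olefination), followed by thermal equilibration of the new C11=C12 bond, is the standard C15 + C10 carotenoid coupling.

Step 21
Reactants: 28 C25 aldehyde; 18 ring B phosphonium salt
Product: 30 ethyl (2E)-2-methyl-4-[(1R,5S)-4,6,6-trimethyl-5-[(1E,3E,5E,7E,9E,11E,13E,15E,17E)-3,7,12,16-tetramethyl-18-[(1R,5S)-2,6,6-trimethyl-5-(3-methylbut-2-en-1-yl)cyclohex-2-en-1-yl]octadeca-1,3,5,7,9,11,13,15,17-nonaen-1-yl]cyclohex-3-en-1-yl]but-2-enoate, via ylide 29 (not isolated)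
Conditions: NaOEt, EtOH/CH2Cl2, 0 °C to rt, dark; then heptane, 80 °C (Z to E equilibration)
Reagents that add atoms: none
Why: The second Wittig olefination forms C11'=C12', NaOEt matches the ethyl ester, and thermal equilibration should give the all-E polyene.

Step 22
Reactants: 30 C50 ethyl ester
Product: 31 (2E)-2-methyl-4-[(1R,5S)-4,6,6-trimethyl-5-[(1E,3E,5E,7E,9E,11E,13E,15E,17E)-3,7,12,16-tetramethyl-18-[(1R,5S)-2,6,6-trimethyl-5-(3-methylbut-2-en-1-yl)cyclohex-2-en-1-yl]octadeca-1,3,5,7,9,11,13,15,17-nonaen-1-yl]cyclohex-3-en-1-yl]but-2-en-1-ol (target)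
Conditions: i-Bu2AlH (2.5 equiv), CH2Cl2, −78 °C; aqueous potassium sodium tartrate
Reagents that add atoms: none
Why: 1,2-Reduction of the α,β-unsaturated ester with i-Bu2AlH at low temperature gives the E-allylic alcohol and leaves the polyene and all stereocentres untouched.

**Compound list**

1 | (R)-(−)-carvone | CC(=C)[C@H]1CC(=O)C(C)=CC1 | starting material
2 | (1R,4R,6R)-1-methyl-4-(prop-1-en-2-yl)-7-oxabicyclo[4.1.0]heptan-2-one | CC(=C)[C@@H]1C[C@H]2O[C@@]2(C)C(=O)C1 | intermediate
3 | (5R)-2,3-dihydroxy-2-methyl-5-(prop-1-en-2-yl)cyclohexan-1-one (2-OH trans, 3-OH cis to isopropenyl; not isolated) | CC(=C)[C@@H]1C[C@H](O)[C@@](C)(O)C(=O)C1 | intermediate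
4 | (3R)-5-oxo-3-(prop-1-en-2-yl)pentanoic acid | CC(=C)[C@H](CC=O)CC(=O)O | intermediate
5 | ethyl (3R)-5-oxo-3-(prop-1-en-2-yl)pentanoate | CC(=C)[C@H](CC=O)CC(=O)OCC | intermediate
6 | ethyl but-2-ynoate | CC#CC(=O)OCC | starting material
7 | [(2E)-4-ethoxy-4-oxobut-2-en-2-yl]triphenylphosphonium bromide | CCOC(=O)/C=C(\C)[P+](c1ccccc1)(c1ccccc1)c1ccccc1.[Br-] | intermediate
8 | [(5R)-7-ethoxy-3-(ethoxycarbonyl)-4,4-dimethyl-7-oxo-5-(2-oxoethyl)heptan-2-yl]triphenylphosphonium bromide (epimers at C2 and C3; not isolated) | CCOC(=O)C[C@@H](CC=O)C(C)(C)C(C(=O)OCC)C(C)[P+](c1ccccc1)(c1ccccc1)c1ccccc1.[Br-] | intermediate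
9 | ethyl (3R)-5-(ethoxycarbonyl)-4,4-dimethyl-3-(2-oxoethyl)-6-(triphenyl-λ5-phosphanylidene)heptanoate (epimers at C5; not isolated) | CCOC(=O)C[C@@H](CC=O)C(C)(C)C(C(=O)OCC)C(C)=P(c1ccccc1)(c1ccccc1)c1ccccc1 | intermediate
10 | ethyl (1S,5R)-5-(2-ethoxy-2-oxoethyl)-2,6,6-trimethylcyclohex-2-ene-1-carboxylate (2,6-trans) | CCOC(=O)[C@H]1C(C)=CC[C@H](CC(=O)OCC)C1(C)C | intermediate
11 | dilithium bis-enolate of 10: (5R)-1-[ethoxy(lithiooxy)methylidene]-5-[2-ethoxy-2-(lithiooxy)ethenyl]-2,6,6-trimethylcyclohex-2-ene (not isolated) | CCOC(O[Li])=C1C(C)=CC[C@H](C=C(OCC)O[Li])C1(C)C | intermediate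
12 | ethyl (1R,5R)-5-(2-ethoxy-2-oxoethyl)-2,6,6-trimethylcyclohex-2-ene-1-carboxylate (2,6-cis) | CCOC(=O)C[C@H]1CC=C(C)[C@@H](C(=O)OCC)C1(C)C | intermediate
13 | [(1S,5R)-5-(2-hydroxyethyl)-2,6,6-trimethylcyclohex-2-en-1-yl]methanol | OC[C@H]1C(C)=CC[C@H](CCO)C1(C)C | intermediate
14 | (1S,5R)-2,6,6-trimethyl-5-(2-oxoethyl)cyclohex-2-ene-1-carbaldehyde | O=C[C@H]1C(C)=CC[C@H](CC=O)C1(C)C | intermediate
15 | ethyl (2E)-4-[(1R,5S)-5-formyl-4,6,6-trimethylcyclohex-3-en-1-yl]-2-methylbut-2-enoate | O=C[C@H]1C(C)=CC[C@H](C/C=C(\C)C(=O)OCC)C1(C)C | intermediate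
16 | ethyl (2E)-2-methyl-4-[(1R,5S)-4,6,6-trimethyl-5-[(1E)-3-oxobut-1-en-1-yl]cyclohex-3-en-1-yl]but-2-enoate | CC(=O)/C=C/[C@H]1C(C)=CC[C@H](C/C=C(\C)C(=O)OCC)C1(C)C | intermediate
17 | ethyl (2E)-4-[(1R,5S)-5-[(1E)-3-hydroxy-3-methylpenta-1,4-dien-1-yl]-4,6,6-trimethylcyclohex-3-en-1-yl]-2-methylbut-2-enoate (carbinol epimers) | C=CC(C)(O)/C=C/[C@H]1C(C)=CC[C@H](C/C=C(\C)C(=O)OCC)C1(C)C | intermediate
18 | [(2E,4E)-5-[(1S,5R)-5-[(2E)-4-ethoxy-3-methyl-4-oxobut-2-en-1-yl]-2,6,6-trimethylcyclohex-2-en-1-yl]-3-methylpenta-2,4-dien-1-yl]triphenylphosphonium bromide | c1ccccc1[P+](c1ccccc1)(c1ccccc1)C/C=C(C)/C=C/[C@H]1C(C)=CC[C@H](C/C=C(\C)C(=O)OCC)C1(C)C.[Br-] | intermediate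
19 | ethyl (1R,5R)-2,6,6-trimethyl-5-(2-oxoethyl)cyclohex-2-ene-1-carboxylate | O=CC[C@H]1CC=C(C)[C@@H](C(=O)OCC)C1(C)C | intermediate
20 | ethyl (1R,5S)-2,6,6-trimethyl-5-(3-methylbut-2-en-1-yl)cyclohex-2-ene-1-carboxylate | CC(C)=CC[C@H]1CC=C(C)[C@@H](C(=O)OCC)C1(C)C | intermediate
21 | [(1R,5S)-2,6,6-trimethyl-5-(3-methylbut-2-en-1-yl)cyclohex-2-en-1-yl]methanol | CC(C)=CC[C@H]1CC=C(C)[C@@H](CO)C1(C)C | intermediate
22 | (1R,5S)-2,6,6-trimethyl-5-(3-methylbut-2-en-1-yl)cyclohex-2-ene-1-carbaldehyde | CC(C)=CC[C@H]1CC=C(C)[C@@H](C=O)C1(C)C | intermediate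
23 | (3E)-4-[(1R,5S)-2,6,6-trimethyl-5-(3-methylbut-2-en-1-yl)cyclohex-2-en-1-yl]but-3-en-2-one | CC(C)=CC[C@H]1CC=C(C)[C@@H](/C=C/C(C)=O)C1(C)C | intermediate
24 | (1E)-3-methyl-1-[(1R,5S)-2,6,6-trimethyl-5-(3-methylbut-2-en-1-yl)cyclohex-2-en-1-yl]penta-1,4-dien-3-ol (carbinol epimers) | CC(C)=CC[C@H]1CC=C(C)[C@@H](/C=C/C(C)(O)C=C)C1(C)C | intermediate
25 | [(2E,4E)-3-methyl-5-[(1R,5S)-2,6,6-trimethyl-5-(3-methylbut-2-en-1-yl)cyclohex-2-en-1-yl]penta-2,4-dien-1-yl]triphenylphosphonium bromide | CC(C)=CC[C@H]1CC=C(C)[C@@H](/C=C/C(C)=C/C[P+](c2ccccc2)(c2ccccc2)c2ccccc2)C1(C)C.[Br-] | intermediate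
26 | (2E,4E,6E)-2,7-dimethylocta-2,4,6-trienedial | O=C/C(C)=C/C=C/C=C(C)/C=O | starting material
27 | [(2E,4E)-3-methyl-5-[(1R,5S)-2,6,6-trimethyl-5-(3-methylbut-2-en-1-yl)cyclohex-2-en-1-yl]penta-2,4-dien-1-ylidene]triphenyl-λ5-phosphane (not isolated) | CC(C)=CC[C@H]1CC=C(C)[C@@H](/C=C/C(C)=C/C=P(c2ccccc2)(c2ccccc2)c2ccccc2)C1(C)C | intermediate
28 | (2E,4E,6E,8E,10E,12E)-2,7,11-trimethyl-13-[(1R,5S)-2,6,6-trimethyl-5-(3-methylbut-2-en-1-yl)cyclohex-2-en-1-yl]trideca-2,4,6,8,10,12-hexaenal | CC(C)=CC[C@H]1CC=C(C)[C@@H](/C=C/C(C)=C/C=C/C(C)=C/C=C/C=C(C)/C=O)C1(C)C | intermediate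
29 | ethyl (2E)-2-methyl-4-[(1R,5S)-4,6,6-trimethyl-5-[(1E,3E)-3-methyl-5-(triphenyl-λ5-phosphanylidene)penta-1,3-dien-1-yl]cyclohex-3-en-1-yl]but-2-enoate (not isolated) | c1ccccc1P(c1ccccc1)(c1ccccc1)=C/C=C(C)/C=C/[C@H]1C(C)=CC[C@H](C/C=C(\C)C(=O)OCC)C1(C)C | intermediate
30 | ethyl (2E)-2-methyl-4-[(1R,5S)-4,6,6-trimethyl-5-[(1E,3E,5E,7E,9E,11E,13E,15E,17E)-3,7,12,16-tetramethyl-18-[(1R,5S)-2,6,6-trimethyl-5-(3-methylbut-2-en-1-yl)cyclohex-2-en-1-yl]octadeca-1,3,5,7,9,11,13,15,17-nonaen-1-yl]cyclohex-3-en-1-yl]but-2-enoate | CC(C)=CC[C@H]1CC=C(C)[C@@H](/C=C/C(C)=C/C=C/C(C)=C/C=C/C=C(C)/C=C/C=C(C)/C=C/[C@H]2C(C)=CC[C@H](C/C=C(\C)C(=O)OCC)C2(C)C)C1(C)C | intermediate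
31 | (2E)-2-methyl-4-[(1R,5S)-4,6,6-trimethyl-5-[(1E,3E,5E,7E,9E,11E,13E,15E,17E)-3,7,12,16-tetramethyl-18-[(1R,5S)-2,6,6-trimethyl-5-(3-methylbut-2-en-1-yl)cyclohex-2-en-1-yl]octadeca-1,3,5,7,9,11,13,15,17-nonaen-1-yl]cyclohex-3-en-1-yl]but-2-en-1-ol (2'R,6'S hydroxylated ring, 2S,6R prenyl ring in carotenoid numbering) | CC(C)=CC[C@H]1CC=C(C)[C@@H](/C=C/C(C)=C/C=C/C(C)=C/C=C/C=C(C)/C=C/C=C(C)/C=C/[C@H]2C(C)=CC[C@H](C/C=C(\C)CO)C2(C)C)C1(C)C | target

**Totals and risks**

Total step count: 22. Longest linear sequence: 15 steps (1, 2, 3, 5, 6, 13 to 22).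

Steps most likely to fail:

1. Step 5 (proposed new method). What may go wrong: conjugate reduction of 7 by the iron hydride instead of radical addition; loss of PPh3 by β-elimination after the base is added instead of ylide formation and ring closure; or a C6 epimer ratio far on the cis side, which would leave ring B short because step 6 only converts trans into cis. Fallback with known chemistry, from 5 back to 10: Wittig reaction of 5 with (1-methoxyethylidene)triphenylphosphorane gives ethyl (3R)-6-methoxy-3-(prop-1-en-2-yl)hept-5-enoate F1. Dilute aqueous acid hydrolyses it to the methyl ketone ethyl (3R)-6-oxo-3-(prop-1-en-2-yl)heptanoate F2. HWE reaction with triethyl phosphonoacetate (NaH, THF) and chromatography give diethyl (2E,6R)-3-methyl-6-(prop-1-en-2-yl)oct-2-enedioate F3. Protic acid (85% H3PO4, or H2SO4 in HCO2H at 0 °C) then protonates the isopropenyl group; the tertiary cation at C1 is captured by the enoate α-carbon (C6) and a proton is lost from C4, the classical geranate to α-cyclogeranate cyclisation. Chromatography returns the trans diester to the route at 10; the cis epimer that forms alongside is 12 and enters at step 13.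

2. Step 6. What may go wrong: poor facial selectivity in the protonation, protonation at the γ-carbon with migration of the double bond into conjugation, incomplete removal of the hindered C6 hydrogen, or loss of ethoxide from the ester enolate on warming. Fallback that drops the epimerisation, from 5 back to 12: the annulation of 5 with 7 (step 5) is run on a larger scale and 12 is taken only as the cis epimer that forms there beside 10, separated by chromatography on AgNO3-impregnated silica. This makes no new compound (F0); if that cis fraction is small, the cyclisation described under step 5 is a second source of the same epimer.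

3. Step 17. What may go wrong: epimerisation of the formyl-bearing carbon of the cis aldehyde 22 towards trans, or migration of the ring double bond into conjugation, during the basic olefination. Fallback that reverses the polarity at C7, from 21 back to 25: alcohol 21 is converted with CBr4/PPh3 into [(1R,5S)-2,6,6-trimethyl-5-(3-methylbut-2-en-1-yl)cyclohex-2-en-1-yl]methyl bromide F4, which is heated with PPh3 to give {[(1R,5S)-2,6,6-trimethyl-5-(3-methylbut-2-en-1-yl)cyclohex-2-en-1-yl]methyl}triphenylphosphonium bromide F5. Its ylide (n-BuLi, THF) is condensed with (2E)-4,4-dimethoxy-2-methylbut-2-enal to give (2E,4E)-1,1-dimethoxy-3-methyl-5-[(1R,5S)-2,6,6-trimethyl-5-(3-methylbut-2-en-1-yl)cyclohex-2-en-1-yl]penta-2,4-diene F6 after equilibration of the new alkene with a trace of I2. Aqueous acid gives the dienal (2E,4E)-3-methyl-5-[(1R,5S)-2,6,6-trimethyl-5-(3-methylbut-2-en-1-yl)cyclohex-2-en-1-yl]penta-2,4-dienal F7, NaBH4 gives the dienol (2E,4E)-3-methyl-5-[(1R,5S)-2,6,6-trimethyl-5-(3-methylbut-2-en-1-yl)cyclohex-2-en-1-yl]penta-2,4-dien-1-ol F8, and PPh3·HBr converts F8 into 25. In this sequence the ring carbon next to C7 never carries a carbonyl group.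

**Further compounds**

F1 | step 5 | ethyl (3R)-6-methoxy-3-(prop-1-en-2-yl)hept-5-enoate (E/Z mixture) | CC(=C)[C@H](CC=C(C)OC)CC(=O)OCC
F2 | step 5 | ethyl (3R)-6-oxo-3-(prop-1-en-2-yl)heptanoate | CC(=C)[C@H](CCC(C)=O)CC(=O)OCC
F3 | step 5 | diethyl (2E,6R)-3-methyl-6-(prop-1-en-2-yl)oct-2-enedioate | CC(=C)[C@H](CC/C(C)=C/C(=O)OCC)CC(=O)OCC
F0 | step 6 | none | none
F4 | step 17 | [(1R,5S)-2,6,6-trimethyl-5-(3-methylbut-2-en-1-yl)cyclohex-2-en-1-yl]methyl bromide | CC(C)=CC[C@H]1CC=C(C)[C@@H](CBr)C1(C)C
F5 | step 17 | {[(1R,5S)-2,6,6-trimethyl-5-(3-methylbut-2-en-1-yl)cyclohex-2-en-1-yl]methyl}triphenylphosphonium bromide | CC(C)=CC[C@H]1CC=C(C)[C@@H](C[P+](c2ccccc2)(c2ccccc2)c2ccccc2)C1(C)C.[Br-]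
F6 | step 17 | (2E,4E)-1,1-dimethoxy-3-methyl-5-[(1R,5S)-2,6,6-trimethyl-5-(3-methylbut-2-en-1-yl)cyclohex-2-en-1-yl]penta-2,4-diene | CC(C)=CC[C@H]1CC=C(C)[C@@H](/C=C/C(C)=C/C(OC)OC)C1(C)C
F7 | step 17 | (2E,4E)-3-methyl-5-[(1R,5S)-2,6,6-trimethyl-5-(3-methylbut-2-en-1-yl)cyclohex-2-en-1-yl]penta-2,4-dienal | CC(C)=CC[C@H]1CC=C(C)[C@@H](/C=C/C(C)=C/C=O)C1(C)C
F8 | step 17 | (2E,4E)-3-methyl-5-[(1R,5S)-2,6,6-trimethyl-5-(3-methylbut-2-en-1-yl)cyclohex-2-en-1-yl]penta-2,4-dien-1-ol | CC(C)=CC[C@H]1CC=C(C)[C@@H](/C=C/C(C)=C/CO)C1(C)C
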